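The constants used here belong to no real substance.

J.G is the product we want, and a second G turns it into G.J.G.

| flask | J | G | temperature | time | remark |
|---|---|---|---|---|---|
| west | 0.41 M (fed, over 5.0 s) | 0.369 M | 0 °C | 1.0 min | all else is in the flask from the start; the feed brings no volume worth counting |
| north | 0.41 M | 0.369 M (fed, over 50 s) | 0 °C | 1.0 min | all else is in the flask from the start; the feed brings no volume worth counting |
| south | 0.41 M | 0.369 M (fed, over 50 s) |  | 1.0 min | the addition at −30 °C, then warmed to 0 °C; the feed brings no volume worth counting |
| north-east | 0.41 M | 0.369 M |  | 1.0 min | everything together at the start at −30 °C, warmed to 0 °C at 50 s |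
| north-west | 0.41 M (fed, over 50 s) | 0.369 M | 0 °C | 1.0 min | all else is in the flask from the start; the feed brings no volume worth counting |

    J + G → J.G (k1 = 0.382 M⁻¹ s⁻¹, Ea1 = 47.0 kJ mol⁻¹)
    G + J.G ⇌ G.J.G (K2 = 2.41 M⁻¹, k2 = 0.163 M⁻¹ s⁻¹, Ea2 = 35.0 kJ mol⁻¹, ΔH2 = 7.00 kJ mol⁻¹)
    Q ⇌ J.G, rate k3*(cs3 - [J.G]) while solid is left; crystals form when [J.G] > cs3 (cs3 = 0.15 M, k3 = 0.730 s⁻¹)
    (constants at 0 °C)

- J.G is meant together with its Q
- solid, in amounts per volume of the solution: Q
- constants are those at 0 °C; use the activation energies and enthalpies for any other temperature

- which flask leads in share of J.G in J.G plus G.J.G ("all alike" within 1.5 percentage points) (west / north / south / north-east / north-west / all alike)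
- share of J.G in J.G plus G.J.G at the end, west
- share of J.G in J.G plus G.J.G at the end, north
- share of J.G in J.G plus G.J.G at the end, south
- share of J.G in J.G plus G.J.G at the end, north-east
- share of J.G in J.G plus G.J.G at the end, north-west

1. The clock. The lifetime of J against the whole G charge at 0 °C is 7.09 s. We count how many such lifetimes each flask has before the end.

2. Feed time. A steady feed enters on average at half its length. West, fed over 5.0 s, therefore counts 8.11 lifetimes, and north, fed over 50 s, counts 4.93.

3. Which reagent is fed. North feeds G and north-west feeds J, but north-west counts the same 4.93, so our hand count cannot separate them.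

4. Cold. At −30 °C, the first step is slower by a factor of 12.9, so the lifetime becomes 91.2 s. South counts 1.68 and north-east 1.96, both fewer than north.

5. What the count gives. G is the limiting reagent, but the charges lie close, so the fraction of J left should be about 1/(1 + count). That gives 11.0% for west and 33.8% for north-east. At equilibrium of the second step, [G.J.G]/[J.G] for dissolved J.G equals 2.41 M⁻¹ times [G], so less G should mean a larger share of J.G. We expect west first, the two 50 s feeds next and the cold flasks last, and we commit to no share figures.

6. The forecast names west, with 96% for west, 89.5% for north, 84% for south, 84% for north-east and 90% for north-west. Its grounds are that “west has the longest time at 0 °C for this clean-up”.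

7. The flasks give 96.1% for west, 92.0% for north, 87.3% for south, 86.9% for north-east and 89.6% for north-west, so west leads, and west is also the flask with the highest count.

In north-east, the first step ran through the cold stage, with half of its turnover up to the end done by 0.692 min, and at the warming J stood at 65.9% of the J charged and Q at 0%. Q then formed at 0 °C, with half of that turnover up to the end done by 0.932 min, and at the end J stood at 39.4% of the J charged, against our 33.8%, with G.J.G at 7.92%. The same north-east flask read at 25 s, still cold, counts 0.274 lifetimes, so the rule gives 78.5% of J left, and the reading is 78.9% of the J charged.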